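Atoms are numbered around the rings: C1 is the methylated ring-fusion carbon, C2/C3 the cyclopentane methylenes, C4 the isopropyl carbinol, C5 the ring-fusion CH, C6 the acyloxy carbon, C7 its neighbouring CH2, C8/C9 the enone β/α carbons and C10 the carbonyl. Breaking C1–C5 and C8–C9 turns the C9–C10–C1 ketone unit into a 2-ethoxyallyl cation and C5–C8 of the seven-membered ring into a 6-silyloxy diene, joined through C2–C4 of the cyclopentane. A single intramolecular (4+3) cycloaddition of an acyclic tertiary 2-ethoxyallyl alcohol bearing a (Z,E)-2-silyloxydiene should close both rings and relay the C4 configuration to C1 and C5; the acid-labile carbinol is installed just before.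

Key step: step 14

Remarks on the chemistry:
- (E)-1-Bromoprop-1-ene, methyl chloroformate and D-(−)-diethyl tartrate are taken as commercial.
- Carbinol centres that are erased later (C6 in 17, 18 and 21; C1 in 21–24) are carried as epimer mixtures and left undefined in the SMILES.
- C8 in 27–31 is drawn as the epimer expected from suprafacial addition; step 18 removes it.
- Names of bicyclic compounds use the bicyclo[5.3.0]decane skeleton with the numbering of the first paragraph ("route numbering").
- Compounds 21–24 contain the 1-ethoxyvinyl group and should be purified on Et3N-deactivated silica.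

Step 1
Reactants: 1 hex-5-yn-2-one
Product: 2 2-(but-3-yn-1-yl)-2-methyl-1,3-dioxolane
Conditions: HOCH2CH2OH, TsOH (cat.), benzene, reflux, Dean–Stark
Reagents that add atoms: ethylene glycol, OCCO
Why: Acid-catalysed ketalisation with azeotropic removal of water masks the methyl ketone (the future C1) for the organometallic and hydride steps, the terminal alkyne being inert.

Step 2
Reactants: 2 2-(but-3-yn-1-yl)-2-methyl-1,3-dioxolane; 3 methyl chloroformate
Product: 5 methyl 5-(2-methyl-1,3-dioxolan-2-yl)pent-2-ynoate, via lithium acetylide 4 (not isolated)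
Conditions: n-BuLi, THF, −78 °C; then ClCO2Me, −78 → 0 °C
Reagents that add atoms: methyl chloroformate (3), COC(=O)Cl
Why: Deprotonation of the terminal alkyne and C-acylation of the lithium acetylide with a chloroformate is the standard alkynoate synthesis and supplies C6.

Step 3
Reactants: 5 methyl 5-(2-methyl-1,3-dioxolan-2-yl)pent-2-ynoate; 6 isopropylmagnesium chloride
Product: 9 methyl (2E)-5-(2-methyl-1,3-dioxolan-2-yl)-3-(propan-2-yl)pent-2-enoate, via isopropylcopper 7 (not isolated), via alkenylcopper adduct 8 (not isolated)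
Conditions: i-PrMgCl, CuI (1 equiv), THF, −78 °C; MeOH, −78 °C
Reagents that add atoms: isopropylmagnesium chloride (6), CC(C)[Mg]Cl
Why: syn-Carbocupration of the alkynoate and protonation of the alkenylcopper with retention at −78 °C should give the isomer with isopropyl trans to the ester, the alkene geometry from which the epoxidation face is read.

Step 4
Reactants: 9 methyl (2E)-5-(2-methyl-1,3-dioxolan-2-yl)-3-(propan-2-yl)pent-2-enoate
Product: 10 (2E)-5-(2-methyl-1,3-dioxolan-2-yl)-3-(propan-2-yl)pent-2-en-1-ol
Conditions: i-Bu2AlH, CH2Cl2, −78 °C; aq. potassium sodium tartrate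
Reagents that add atoms: none
Why: 1,2-Reduction of the enoate with the aluminium hydride gives the allylic alcohol without touching the ketal or the alkene geometry.

Step 5
Reactants: 10 (2E)-5-(2-methyl-1,3-dioxolan-2-yl)-3-(propan-2-yl)pent-2-en-1-ol
Product: 11 [(2R,3R)-3-[2-(2-methyl-1,3-dioxolan-2-yl)ethyl]-3-(propan-2-yl)oxiran-2-yl]methanol
Conditions: Ti(OiPr)4 (10 mol %), D-(−)-diethyl tartrate (12 mol %), t-BuOOH, 4 Å MS, CH2Cl2, −20 °C
Reagents that add atoms: tert-butyl hydroperoxide, CC(C)(C)OO
Why: Sharpless asymmetric epoxidation, in which reagent control by the D-(−)-tartrate delivers oxygen to the face that makes both epoxide carbons R (isopropyl trans to CH2OH), so that C4 acquires the configuration of the target.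

Step 6
Reactants: 11 [(2R,3R)-3-[2-(2-methyl-1,3-dioxolan-2-yl)ethyl]-3-(propan-2-yl)oxiran-2-yl]methanol
Product: 12 (3S)-5-(2-methyl-1,3-dioxolan-2-yl)-3-(propan-2-yl)pentane-1,3-diol
Conditions: NaAlH2(OCH2CH2OMe)2, THF, 0 °C
Reagents that add atoms: none
Why: Regioselective reductive opening of a 2,3-epoxy alcohol, the aluminium alkoxide delivering hydride intramolecularly to the carbon next to CH2OH (C5), so that the 1,3-diol forms and the C4–O bond and its configuration are untouched.

Step 7
Reactants: 12 (3S)-5-(2-methyl-1,3-dioxolan-2-yl)-3-(propan-2-yl)pentane-1,3-diol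
Product: 13 2-methyl-2-[(3S)-3-(propan-2-yl)-3,5-bis(triethylsilyloxy)pentyl]-1,3-dioxolane
Conditions: TESOTf, 2,6-lutidine, CH2Cl2, −78 → 0 °C
Reagents that add atoms: triethylsilyl trifluoromethanesulfonate, CC[Si](CC)(CC)OS(=O)(=O)C(F)(F)F
Why: Silylation with a silyl triflate and a hindered base reaches the tertiary as well as the primary hydroxyl, and a ketone-derived dioxolane tolerates these conditions.

Step 8
Reactants: 13 2-methyl-2-[(3S)-3-(propan-2-yl)-3,5-bis(triethylsilyloxy)pentyl]-1,3-dioxolane
Product: 14 (3S)-5-(2-methyl-1,3-dioxolan-2-yl)-3-(propan-2-yl)-3-(triethylsilyloxy)pentanal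
Conditions: (COCl)2, DMSO, CH2Cl2, −78 → −30 °C; Et3N
Reagents that add atoms: none
Why: Under Swern conditions a primary triethylsilyl ether is cleaved by the chlorosulfonium reagent and oxidised directly to the aldehyde while the tertiary silyl ether stays, a known selective oxidative desilylation that saves a separate deprotection.

Step 9
Reactants: 14 (3S)-5-(2-methyl-1,3-dioxolan-2-yl)-3-(propan-2-yl)-3-(triethylsilyloxy)pentanal; 15 (E)-1-bromoprop-1-ene
Product: 17 (2E,6S)-8-(2-methyl-1,3-dioxolan-2-yl)-6-(propan-2-yl)-6-(triethylsilyloxy)oct-2-en-4-ol (C4 epimers), via (E)-prop-1-enyllithium 16 (not isolated)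
Conditions: t-BuLi (2 equiv per bromide), Et2O, −78 °C; then 14, −78 °C; H2O at −78 °C
Reagents that add atoms: (E)-1-bromoprop-1-ene (15), C/C=C/Br
Why: Bromine–lithium exchange with retention of alkene geometry and 1,2-addition of the alkenyllithium to the aldehyde install C7, C8 and the C8 methyl; the new carbinol centre (C6) forms unselectively and is erased by the oxidation in step 12, and the cold quench prevents silyl migration to the new alkoxide.

Step 10
Reactants: 17 (2E,6S)-8-(2-methyl-1,3-dioxolan-2-yl)-6-(propan-2-yl)-6-(triethylsilyloxy)oct-2-en-4-ol (C4 epimers)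
Product: 18 (5S,8E)-7-hydroxy-5-(propan-2-yl)-5-(triethylsilyloxy)dec-8-en-2-one (C7 epimers)
Conditions: PPTS, acetone–H2O, 45 °C
Reagents that add atoms: water, O
Why: Mild acid-catalysed ketal hydrolysis frees the methyl ketone, while the hindered tertiary triethylsilyl ether, which must stay to keep the C4 oxygen from ketalising the ketone, and the allylic alcohol are stable to pyridinium tosylate.

Step 11
Reactants: 18 (5S,8E)-7-hydroxy-5-(propan-2-yl)-5-(triethylsilyloxy)dec-8-en-2-one (C7 epimers); 19 ethyl vinyl ether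
Product: 21 (6S,9E)-2-ethoxy-3-methyl-6-(propan-2-yl)-6-(triethylsilyloxy)undeca-1,9-diene-3,8-diol (C3 and C8 epimers), via 1-ethoxyvinyllithium 20 (not isolated)
Conditions: t-BuLi, THF, −78 → 0 °C; then 18 (reagent in excess), −78 °C; aq. NaHCO3 at −78 °C
Reagents that add atoms: ethyl vinyl ether (19), C=COCC
Why: α-Lithiation of the vinyl ether and 1,2-addition of this acyl-anion equivalent to the methyl ketone (the first equivalent deprotonates the C6 hydroxyl) create the tertiary 2-ethoxyallyl alcohol; the C1 configuration is deliberately left uncontrolled because ionisation erases it.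

Step 12
Reactants: 21 (6S,9E)-2-ethoxy-3-methyl-6-(propan-2-yl)-6-(triethylsilyloxy)undeca-1,9-diene-3,8-diol (C3 and C8 epimers)
Product: 22 (2E,6S)-10-ethoxy-9-hydroxy-9-methyl-6-(propan-2-yl)-6-(triethylsilyloxy)undeca-2,10-dien-4-one (C9 epimers)
Conditions: MnO2 (activated, excess), CH2Cl2, rt
Reagents that add atoms: none
Why: Allylic oxidation with MnO2 converts only the secondary allylic alcohol to the enone under neutral conditions that spare the tertiary alcohol, the silyl ether and the acid-labile enol ether.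

Step 13
Reactants: 22 (2E,6S)-10-ethoxy-9-hydroxy-9-methyl-6-(propan-2-yl)-6-(triethylsilyloxy)undeca-2,10-dien-4-one (C9 epimers)
Product: 24 (6R,7Z,9E)-8-(tert-butyldimethylsilyloxy)-2-ethoxy-3-methyl-6-(propan-2-yl)-6-(triethylsilyloxy)undeca-1,7,9-trien-3-ol (C3 epimers), via dilithium alkoxide enolate 23 (not isolated)
Conditions: LiN(i-Pr)2 (2.3 equiv), THF–DMPU, −78 °C; TBSCl, −78 → −40 °C; aq. NaHCO3
Reagents that add atoms: tert-butyldimethylsilyl chloride, CC(C)(C)[Si](C)(C)Cl
Why: Kinetic α'-deprotonation of the enone at C5 (cross-conjugated enolate) and O-silylation of the enolate, which is far faster than silylation of the hindered tertiary lithium alkoxide by TBSCl, should give the (Z)-2-silyloxydiene with the C1 hydroxyl free after work-up.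

Step 14
Reactants: 24 (6R,7Z,9E)-8-(tert-butyldimethylsilyloxy)-2-ethoxy-3-methyl-6-(propan-2-yl)-6-(triethylsilyloxy)undeca-1,7,9-trien-3-ol (C3 epimers)
Product: 27 (1S,4R,5S,8R)-6-(tert-butyldimethylsilyloxy)-1,8-dimethyl-4-(propan-2-yl)-4-(triethylsilyloxy)bicyclo[5.3.0]dec-6-en-10-one (route numbering), via ethoxyallyl cation 25 (not isolated), via oxocarbenium cycloadduct 26 (not isolated)
Conditions: Tf2O, 2,6-lutidine, CH2Cl2 (high dilution), −78 °C; aq. NaHCO3
Reagents that add atoms: water, O
Why: Triflation of the only free hydroxyl and loss of triflate should give the planar 2-ethoxyallyl cation 25 (C9–C10–C1) from either C1 epimer while the two silyl ethers stay inert to Tf2O, and the cation then engages the tethered 2-silyloxydiene in an intramolecular (4+3) cycloaddition, the known reaction type of alkoxyallyl cations with tethered dienes that gives fused five-seven ketones. The cyclopentane is closed by 5-exo attack of the enol-ether carbon C5 on the substituted cation terminus C1, and the cycloheptene by 7-endo capture of the resulting C6–C8 silyloxyallyl cation at C8 by C9 of the newly formed ethyl enol ether; water at the quench converts oxocarbenium 26 into the C10 ketone. C5 is controlled by the C4 centre, whose isopropyl group sits pseudoequatorial in the envelope-like fold so that the diene arm on C5 ends up trans to it and cis to the C4 silyloxy group. C1 is controlled by the same fold, because the small methyl group rather than the ethoxyallyl arm takes the site cis to the pseudoaxial C4 oxygen, which makes the ring fusion trans. C8 follows from suprafacial bonding to the (E)-propenyl terminus and is erased in step 18. The step needs chemoselective ionisation at C1, secured by C1 carrying the only free hydroxyl, and the correct C1/C4 relationship, secured by the fold described, whereas C5 would remain correctable by enolisation towards C6.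

Step 15
Reactants: 27 (1S,4R,5S,8R)-6-(tert-butyldimethylsilyloxy)-1,8-dimethyl-4-(propan-2-yl)-4-(triethylsilyloxy)bicyclo[5.3.0]dec-6-en-10-one (route numbering)
Product: 28 (1S,4R,5R,8S)-4-hydroxy-1,8-dimethyl-4-(propan-2-yl)bicyclo[5.3.0]decane-6,10-dione (route numbering)
Conditions: HF·pyridine, pyridine, THF, 0 °C → rt
Reagents that add atoms: none
Why: Buffered fluoride desilylation cleaves the silyl enol ether (protonation at C7 gives the C6 ketone) and the tertiary silyl ether under conditions too mild for retro-aldol cleavage or dehydration of the β-hydroxy ketone, and no stereocentre changes (the descriptors at C5 and C8 change only through priority).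

Step 16
Reactants: 28 (1S,4R,5R,8S)-4-hydroxy-1,8-dimethyl-4-(propan-2-yl)bicyclo[5.3.0]decane-6,10-dione (route numbering)
Product: 29 (1S,4R,5S,6S,8S)-4,6-dihydroxy-1,8-dimethyl-4-(propan-2-yl)bicyclo[5.3.0]decan-10-one (route numbering)
Conditions: Me4NBH(OAc)3, MeCN–AcOH, −20 °C
Reagents that add atoms: none
Why: Evans–Saksena hydroxyl-directed reduction, in which the C4 hydroxyl binds boron and delivers hydride intramolecularly to the face of the C6 ketone on which it sits, should give the C6 alcohol anti to the C4 hydroxyl (6S), while the C10 ketone, lacking a β-hydroxyl, is not reduced by this mild hydride.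

Step 17
Reactants: 29 (1S,4R,5S,6S,8S)-4,6-dihydroxy-1,8-dimethyl-4-(propan-2-yl)bicyclo[5.3.0]decan-10-one (route numbering); 30 3,4-dimethoxybenzoyl chloride
Product: 31 (1S,4R,5S,6S,8S)-4-hydroxy-1,8-dimethyl-10-oxo-4-(propan-2-yl)bicyclo[5.3.0]decan-6-yl 3,4-dimethoxybenzoate (route numbering)
Conditions: 3,4-(MeO)2C6H3COCl, DMAP, Et3N, CH2Cl2, 0 °C → rt
Reagents that add atoms: 3,4-dimethoxybenzoyl chloride (30), COc1ccc(C(=O)Cl)cc1OC
Why: DMAP-catalysed acylation takes place at the secondary C6 hydroxyl only, the tertiary C4 hydroxyl being too hindered to acylate.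

Step 18
Reactants: 31 (1S,4R,5S,6S,8S)-4-hydroxy-1,8-dimethyl-10-oxo-4-(propan-2-yl)bicyclo[5.3.0]decan-6-yl 3,4-dimethoxybenzoate (route numbering)
Product: 32 (1S,4R,5S,6S)-4-hydroxy-1,8-dimethyl-10-oxo-4-(propan-2-yl)bicyclo[5.3.0]dec-8-en-6-yl 3,4-dimethoxybenzoate (route numbering), the target CNP0111132.1
Conditions: IBX, 4-methoxypyridine N-oxide, DMSO, 25–40 °C
Reagents that add atoms: none
Why: IBX-mediated α,β-dehydrogenation of a ketone can only proceed through the C9 enol because C1 is quaternary, so the C8–C9 double bond should form regiospecifically with loss of the C8 stereocentre, and the near-neutral medium avoids vinylogous elimination of the C6 ester.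

Compound list
1 | hex-5-yn-2-one | CC(=O)CCC#C | starting material
2 | 2-(but-3-yn-1-yl)-2-methyl-1,3-dioxolane | CC1(CCC#C)OCCO1 | intermediate
3 | methyl chloroformate | COC(=O)Cl | starting material
4 | lithium acetylide of 2 (not isolated) | CC1(CCC#C[Li])OCCO1 | intermediate
5 | methyl 5-(2-methyl-1,3-dioxolan-2-yl)pent-2-ynoate | CC1(CCC#CC(=O)OC)OCCO1 | intermediate
6 | isopropylmagnesium chloride | CC(C)[Mg]Cl | starting material
7 | isopropylcopper (not isolated) | CC(C)[Cu] | intermediate
8 | alkenylcopper adduct of 5, copper on C2 cis to isopropyl (not isolated) | CC1(CC/C(C(C)C)=C(/[Cu])C(=O)OC)OCCO1 | intermediate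
9 | methyl (2E)-5-(2-methyl-1,3-dioxolan-2-yl)-3-(propan-2-yl)pent-2-enoate | CC1(CC/C(C(C)C)=C\C(=O)OC)OCCO1 | intermediate
10 | (2E)-5-(2-methyl-1,3-dioxolan-2-yl)-3-(propan-2-yl)pent-2-en-1-ol | CC1(CC/C(C(C)C)=C\CO)OCCO1 | intermediate
11 | [(2R,3R)-3-[2-(2-methyl-1,3-dioxolan-2-yl)ethyl]-3-(propan-2-yl)oxiran-2-yl]methanol | CC1(CC[C@@](O2)(C(C)C)[C@H]2CO)OCCO1 | intermediate
12 | (3S)-5-(2-methyl-1,3-dioxolan-2-yl)-3-(propan-2-yl)pentane-1,3-diol | CC1(CC[C@@](O)(C(C)C)CCO)OCCO1 | intermediate
13 | 2-methyl-2-[(3S)-3-(propan-2-yl)-3,5-bis(triethylsilyloxy)pentyl]-1,3-dioxolane | CC1(CC[C@@](O[Si](CC)(CC)CC)(C(C)C)CCO[Si](CC)(CC)CC)OCCO1 | intermediate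
14 | (3S)-5-(2-methyl-1,3-dioxolan-2-yl)-3-(propan-2-yl)-3-(triethylsilyloxy)pentanal | CC1(CC[C@@](O[Si](CC)(CC)CC)(C(C)C)CC=O)OCCO1 | intermediate
15 | (E)-1-bromoprop-1-ene | C/C=C/Br | starting material
16 | (E)-prop-1-enyllithium (not isolated) | C/C=C/[Li] | intermediate
17 | (2E,6S)-8-(2-methyl-1,3-dioxolan-2-yl)-6-(propan-2-yl)-6-(triethylsilyloxy)oct-2-en-4-ol (C4 epimers) | CC1(CC[C@@](O[Si](CC)(CC)CC)(C(C)C)CC(O)/C=C/C)OCCO1 | intermediate
18 | (5S,8E)-7-hydroxy-5-(propan-2-yl)-5-(triethylsilyloxy)dec-8-en-2-one (C7 epimers) | CC(=O)CC[C@@](O[Si](CC)(CC)CC)(C(C)C)CC(O)/C=C/C | intermediate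
19 | ethyl vinyl ether | C=COCC | starting material
20 | 1-ethoxyvinyllithium (not isolated) | C=C([Li])OCC | intermediate
21 | (6S,9E)-2-ethoxy-3-methyl-6-(propan-2-yl)-6-(triethylsilyloxy)undeca-1,9-diene-3,8-diol (C3 and C8 epimers) | C=C(OCC)C(C)(O)CC[C@@](O[Si](CC)(CC)CC)(C(C)C)CC(O)/C=C/C | intermediate
22 | (2E,6S)-10-ethoxy-9-hydroxy-9-methyl-6-(propan-2-yl)-6-(triethylsilyloxy)undeca-2,10-dien-4-one (C9 epimers) | C=C(OCC)C(C)(O)CC[C@@](O[Si](CC)(CC)CC)(C(C)C)CC(=O)/C=C/C | intermediate
23 | dilithium alkoxide enolate of 22 (not isolated) | C=C(OCC)C(C)(O[Li])CC[C@@](O[Si](CC)(CC)CC)(C(C)C)/C=C(O[Li])/C=C/C | intermediate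
24 | (6R,7Z,9E)-8-(tert-butyldimethylsilyloxy)-2-ethoxy-3-methyl-6-(propan-2-yl)-6-(triethylsilyloxy)undeca-1,7,9-trien-3-ol (C3 epimers); key-step precursor | C=C(OCC)C(C)(O)CC[C@@](O[Si](CC)(CC)CC)(C(C)C)/C=C(O[Si](C)(C)C(C)(C)C)/C=C/C | intermediate
25 | 2-ethoxyallyl cation from 24, as triflate (not isolated) | C=C(OCC)[C+](C)CC[C@@](O[Si](CC)(CC)CC)(C(C)C)/C=C(O[Si](C)(C)C(C)(C)C)/C=C/C.[O-]S(=O)(=O)C(F)(F)F | intermediate
26 | O-ethyl oxocarbenium form of cycloadduct 27, as triflate (not isolated) | CC(C)(C)[Si](C)(C)OC1=C[C@H](C)CC(=[O+]CC)[C@@]2(C)CC[C@@](O[Si](CC)(CC)CC)(C(C)C)[C@H]12.[O-]S(=O)(=O)C(F)(F)F | intermediate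
27 | (1S,4R,5S,8R)-6-(tert-butyldimethylsilyloxy)-1,8-dimethyl-4-(propan-2-yl)-4-(triethylsilyloxy)bicyclo[5.3.0]dec-6-en-10-one (route numbering); trans-fused cycloadduct | CC(C)(C)[Si](C)(C)OC1=C[C@H](C)CC(=O)[C@@]2(C)CC[C@@](O[Si](CC)(CC)CC)(C(C)C)[C@H]12 | intermediate
28 | (1S,4R,5R,8S)-4-hydroxy-1,8-dimethyl-4-(propan-2-yl)bicyclo[5.3.0]decane-6,10-dione (route numbering) | O=C1C[C@H](C)CC(=O)[C@@]2(C)CC[C@@](O)(C(C)C)[C@H]12 | intermediate
29 | (1S,4R,5S,6S,8S)-4,6-dihydroxy-1,8-dimethyl-4-(propan-2-yl)bicyclo[5.3.0]decan-10-one (route numbering) | O[C@H]1C[C@H](C)CC(=O)[C@@]2(C)CC[C@@](O)(C(C)C)[C@H]12 | intermediate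
30 | 3,4-dimethoxybenzoyl chloride | COc1ccc(C(=O)Cl)cc1OC | starting material
31 | (1S,4R,5S,6S,8S)-4-hydroxy-1,8-dimethyl-10-oxo-4-(propan-2-yl)bicyclo[5.3.0]decan-6-yl 3,4-dimethoxybenzoate (route numbering) | COc1ccc(C(=O)O[C@H]2C[C@H](C)CC(=O)[C@@]3(C)CC[C@@](O)(C(C)C)[C@H]23)cc1OC | intermediate
32 | (1S,4R,5S,6S)-4-hydroxy-1,8-dimethyl-10-oxo-4-(propan-2-yl)bicyclo[5.3.0]dec-8-en-6-yl 3,4-dimethoxybenzoate (route numbering); CNP0111132.1 | COc1ccc(C(=O)O[C@H]2CC(C)=CC(=O)[C@@]3(C)CC[C@@](O)(C(C)C)[C@H]23)cc1OC | target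

Total step count: 18.
Longest linear sequence: 18 steps (1 → 32); the organometallic partners are made in the flask.

Steps most likely to fail

Step 14. After the C1–C5 bond has formed, the silyloxyallyl cation may lose its silyl group, or be captured at C6 instead of C8, before the seven-membered ring closes; ionisation or participation of the C4 silyloxy oxygen and poor facial control at C1 would also erode the step. The fallback replaces the one-operation cycloaddition by a stepwise polar annulation. Setting out from 24, the same buffered triflation is run but worked up with dilute aqueous acid, so that the first bond alone is harvested as the monocyclic cyclopentyl diketone F1 (C1 carrying methyl and acetyl, C5 carrying the (E)-but-2-enoyl group). The seven-membered ring is then closed under thermodynamic control by base-catalysed intramolecular Michael addition of the acetyl methyl carbon C9 to C8 (KOt-Bu cat., t-BuOH–THF, 0 °C), which should give the C4-silylated bicyclic dione F2. HF·pyridine as in step 15 returns to the route at 28; either C8 epimer serves, since step 18 removes that centre.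

Step 13. Deprotonation may stray to the γ-methyl group, the C5 enolate may expel the C4 silyloxy group, or the C1 alkoxide may be silylated. The fallback avoids strong base. Setting out from 22, the C1 hydroxyl is masked with N-(trimethylsilyl)imidazole (CH2Cl2, rt) to give the trimethylsilyl ether F3. Amine-buffered soft enolisation (TBSOTf, Et3N, CH2Cl2, −78 °C) should then give the thermodynamically preferred (Z)-silyloxydiene F4. K2CO3 in MeOH at 0 °C should cleave only the trimethylsilyl ether and rejoin the route at 24.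

Step 18. Over-oxidation to the 6,8-dienone or thermal vinylogous elimination of the C6 ester may compete under the IBX conditions. The fallback is a Saegusa–Ito oxidation at room temperature. Setting out from 31, TMSOTf and Et3N (CH2Cl2, 0 °C) should form the only possible silyl enol ether (C9=C10) and silylate the C4 hydroxyl, giving the bis(trimethylsilyl) compound F5. Pd(OAc)2 (divalent palladium, one equivalent) in MeCN should give the C4-silylated enone F6. Citric acid in MeOH then removes the tertiary trimethylsilyl ether and delivers 32.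

Further compounds
F1 | step 14 | cyclopentane with C1 methyl and acetyl, C5 (E)-but-2-enoyl, C4 isopropyl and triethylsilyloxy, configurations at C1, C4 and C5 as in 27 | CC(=O)[C@@]1(C)CC[C@@](O[Si](CC)(CC)CC)(C(C)C)[C@@H]1C(=O)/C=C/C
F2 | step 14 | C4 triethylsilyl ether of 28 (C8 epimers) | O=C1CC(C)CC(=O)[C@@]2(C)CC[C@@](O[Si](CC)(CC)CC)(C(C)C)[C@H]12
F3 | step 13 | C1 (undecadienone C9) trimethylsilyl ether of 22 | C=C(OCC)C(C)(O[Si](C)(C)C)CC[C@@](O[Si](CC)(CC)CC)(C(C)C)CC(=O)/C=C/C
F4 | step 13 | C1 (undecatrienol C3) trimethylsilyl ether of 24 | C=C(OCC)C(C)(O[Si](C)(C)C)CC[C@@](O[Si](CC)(CC)CC)(C(C)C)/C=C(O[Si](C)(C)C(C)(C)C)/C=C/C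
F5 | step 18 | C9=C10 trimethylsilyl enol ether and C4 trimethylsilyl ether of 31 | COc1ccc(C(=O)O[C@H]2C[C@H](C)C=C(O[Si](C)(C)C)[C@@]3(C)CC[C@@](O[Si](C)(C)C)(C(C)C)[C@H]23)cc1OC
F6 | step 18 | C4 trimethylsilyl ether of 32 | COc1ccc(C(=O)O[C@H]2CC(C)=CC(=O)[C@@]3(C)CC[C@@](O[Si](C)(C)C)(C(C)C)[C@H]23)cc1OC
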